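(All runs stem from a simulated flask for an exercise.)

The larch run shows target falling while side product climbs, and the reckoning below follows how fast that spoiling goes.

| flask | substrate | reagent | temperature | remark | time |
|---|---|---|---|---|---|
| alder | 10 mM | 7 mM | −35 °C | run made earlier |  |
| larch | 10 mM | 16 mM | −15 °C | run made earlier |  |
| south-east | 10 mM | 10.5 mM | −15 °C |  | 4.0 h |
| east | 10 mM | 10.5 mM | 0 °C |  | 4.0 h |
| north-east | 10 mM | 10.5 mM | −30 °C |  | 4.0 h |

| run | time / h | target / % | side product / % |
|---|---|---|---|
| alder | 0.333 | 34.2 | 0.5 |
| alder | 0.833 | 35.1 | 0.8 |
| alder | 2.00 | 35.3 | 2.7 |
| alder | 2.50 | 33.8 | 3.2 |
| alder | 4.00 | 33.2 | 3.8 |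
| alder | 5.00 | 32.0 | 6.3 |
| alder | 6.00 | 31.5 | 5.9 |
| larch | 0.133 | 49.3 | 1.5 |
| larch | 0.333 | 47.9 | 6.1 |
| larch | 0.667 | 43.5 | 10.7 |
| larch | 1.00 | 40.2 | 14.6 |
| larch | 1.33 | 37.6 | 17.3 |
| larch | 2.00 | 32.7 | 23.4 |
| larch | 2.50 | 31.1 | 27.2 |

(standard deviation of a reading: 0.5 percentage points)

- released group is meant together with its crystals
- solid, in amounts per volume of the solution: crystals
- steps thought possible: substrate + reagent <-> target + released group; 2 reagent -> homo dimer; crystals <-> released group; target + released group -> side product

- the best flask by share of target in all that became target or side product; "all alike" if 1.5 percentage points covers them all (south-east / east / north-east / all alike)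
- share of target in all that became target or side product, south-east
- share of target in all that became target or side product, east
- share of target in all that became target or side product, north-east

Side product forms from target and released group, so its rate carries the concentration of dissolved released group. Apart from crystals, each step that makes or uses one also makes or uses the other, so if no crystals stand, the two fractions of the charge are equal and side product forms at a rate second-order in target. Call κ the spoiling constant: the fraction of side product gained per hour per squared fraction of target. Over a stretch, the product of the target fractions at its two ends stands in for that square.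

The first way counts side product. The larch run gains 26 percentage points in 2.37 h, which gives κ = 0.708 /h. The second way counts target: the rise of its reciprocal per hour gives 0.501 /h, which is smaller. The two part because target falls by 18 points, less than side product gains. Substrate and reagent are thus refilling target, and the second way cheats, so the first is kept. In the alder run the first way reads 0.0885 /h, which puts 8.00 times between the two temperatures.

If target plus side product stays near a total S, side over target grows as κ·S·t. My own reckoning takes S as 0.5 of the charge and gives south-east a share of 41.4 %. For the other two flasks it gives an order and no figure: κ reads less in the colder run, so north-east should rank above south-east and east below it.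

The forecast says north-east, with 46 %, 20 % and 79 % for south-east, east and north-east, because the larch run “fits second-order loss of target”. For south-east it stands above my figure.

The flask gives north-east, with 45.9 %, 19.5 % and 77.9 %.

    substrate + reagent ⇌ target + released group (K = 0.520, k = 2.30 /M/s, Ea = 44.0 kJ/mol, ΔH = −2.00 kJ/mol)
    2 reagent → homo dimer (k = 0.0210 /M/s, Ea = 43.0 kJ/mol)
    crystals ⇌ released group, rate k3*(cs3 - [released group]) while solid is left; crystals form when [released group] > cs3 (solubility = 8.20 mM, k = 0.0920 /s)
    target + released group → side product (k = 0.0690 /M/s, Ea = 50.0 kJ/mol)
    (constants at 0 °C)

South-east at 4.00 h holds 0 mM of crystals, and its released group, 2.42 mM, matches its target of 24.2 %. From 2.00 h on, κ gives a gain of 11 points, and the flask gains 10 points.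

In east the same window reads 2.48 /h, or 3.50 times the larch κ. The neighbour of east with 6.0 mM of substrate has κ scaled with its charge to 1.49 /h, so, with the total of target and side product held as in east, east's side-to-target ratio of 4.12 becomes 2.47, an estimated share of 28.8 %. The computed share of that neighbour is 24.9 %, with target plus side product at 68.5 % against 61.6 % in east.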